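**Proposed synthesis of (13S)-labd-7-ene-15,17-diyl diacetate (CNP0294037.1) from (R)-carvone by a radical closure of ring A**

Compound numbers refer to the list after the steps. Ring atoms carry labdane numbers (C1–C20) throughout, including in the carvone-derived monocycles.

## Analysis of the target

- Target 22 is the diacetate of (13S)-labd-7-ene-15,17-diol, a trans-fused decalin. Ring A (C1–C5, C10) holds the gem-dimethyl carbon C4 and the quaternary C10 with its angular methyl C20. Ring B (C5–C10) holds the C7=C8 alkene.
- C8 carries the acetoxymethyl carbon C17. C9 carries the chain C11–C15, which has a methyl-branched stereocentre at C13 and the second acetate on C15.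
- C5, C9 and C10 are contiguous and mutually fixed: 5α-H and 9α-H both lie anti to the β-methyl on C10, so the fusion is trans and the chain is equatorial.
- C13 is three bonds away from the ring and cannot be relayed from it, so it has to be brought in resolved.
- The sensitive parts are the primary allylic acetate (ionisation, SN2′ attack), the trisubstituted alkene (it can slip to the tetrasubstituted C8=C9 position under acid) and the two base-labile esters. The acetates are therefore put on last.
- The difficulties are the quaternary C10 between two stereocentres, the regiodefined alkene, the oxidation of C17 and the remote C13.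
- The plan rests on ring B. With a methyl-bearing C8, the C7=C8 alkene, an oxygenated C9 and a three-carbon branch on C5, ring B is atom for atom (R)-carvone 1. The stereocentre of 1 is C5, its isopropenyl group is C4 with both methyls, and its α′-carbon is C10.

## Retrosynthetic reasoning

**Acetates and silyl ether (22 ⇒ 21 ⇒ 20).** The two acyl C–O bonds are cut first, giving diol 21. O15 is then masked as the silyl ether 20. An ester on O15 could not pass the organometallic and dissolving-metal steps, whereas a silyl ether can.

**C17–O bond (20 ⇒ 19).** Cutting the C17–O bond returns C17 to the plain methyl group that 1 supplies. Ring B can then be carried unmodified through every C–C bond formation. The forward allylic oxidation must choose C17 over the hindered methine C9 and over C6, which lies at the less substituted alkene end.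

**C7–H bond, alkene position and C9 (19 ⇒ 18 ⇒ 17 ⇒ 16).** The C7–H bond is traced to an enol triflate 18, and 18 to the enolate 17 obtained by dissolving-metal reduction of enone 16. This one reduction has to do three things:
- protonate C9 anti to C20, which sets the C9 stereocentre;
- hold the alkene at C7=C8 instead of the thermodynamic C8=C9 position;
- cleave the sulfonyl group left over from the ring closure.

**C9–C11 bond (16 ⇒ 15 ⇒ 7 + 12).** The ring–chain bond is cut at the former carbonyl carbon of 1. Forward, the organometallic 14 (from 12 through 13) adds to ketone 7, and an oxidative 1,3-transposition of alcohol 15 moves the oxygen to C7. The route is convergent, C13 arrives already resolved, and the face of addition at C9 does not matter because C9 becomes sp2 in 16.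

**Side chain (12 ⇒ 11 ⇒ 10 ⇒ 9 ⇒ 8).** These are functional-group changes only. The acid and ester ends of 8 differentiate the two termini of a nearly symmetrical C5 unit. The acid end becomes C15 and the ester end becomes C11, and this assignment gives 13S.

**C3–C4 bond, ring A (7 ⇒ 6).** This is the central disconnection. C4 is the internal carbon of the isopropenyl group of 6, and as a tertiary radical it forms the gem-dimethyl quaternary centre readily. A polar alkylation at this neopentyl position would not. The acceptor is a vinyl sulfone whose activating group is later removed without trace. The ring fusion is not at stake in this step because C5 and C10 already exist.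

**C10–C1 and C10–C20 bonds (6 ⇒ 3 + 4, 3 ⇒ 1).** Two successive enolate alkylations (through 5 and 2) build the quaternary C10. The methyl group goes in first and the larger electrophile 4 second, so that 4 enters anti to the C5 substituent and places C1 trans to C4.

## Alternatives that were turned down

**Alternative 1: enzymatic bicyclisation.**
- Disconnection: C4–C5 and C9–C10, opening both rings to the acyclic diphosphate A1.
- Key step: a class 2 diterpene synthase protonates the terminal alkene of A1, the two internal alkenes close rings A and B, and a proton is lost from C7, giving A2.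
- For: one step makes both rings, the quaternary C10, three contiguous stereocentres and the C7=C8 alkene with enzymatic fidelity. On this point, and on step count (about five operations from A2), it is stronger than the chosen route.
- Against: A2 has neither the C13 stereocentre nor the C17 oxygen. C13 would need an enantioselective reduction of C13=C14 that leaves C7=C8 alone. C17 would need the same late allylic oxidation as here, so the weakest step is not avoided. The protein must be expressed and A1 supplied, and the reaction runs dilute in water.
- Comparison: the chosen route gives up this density of bond formation. In return it uses catalogue reagents only, buys C13 resolved, and runs on a preparative scale.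

**Alternative 2: intermolecular exo Diels–Alder.**
- Disconnection: C5–C6 and C9–C10 in ring B, giving enal A3 and diene A4.
- Key step: a cationic chiral oxazaborolidine Lewis acid promotes the formyl-exo cycloaddition to A5. Ring A is then closed between the formyl carbon C1 and the allyl arm by methylenation, ring-closing metathesis and a selective hydrogenation.
- For: it is highly convergent. C17 is already oxygenated and the whole chain with C13 is in A4, so there is no late C–H oxidation and no transposition–reduction sequence. On these points it is stronger.
- Against:
  - A3 is an α-methyl enal whose β-carbon carries a fully substituted carbon, and the cycloaddition must create the quaternary C10 beside it. This is a very unreactive class of dienophile.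
  - The C8 substituent of A4 directs electronically against the regiochemistry that the C9 substituent demands.
  - The allylic acetate is exposed to a strong Lewis acid.
  - All three ring stereocentres depend on the catalyst.
  - Closing ring A costs three more steps, one of them a hydrogenation that must spare C7=C8.
- Comparison: the chosen route takes C5 from the chiral pool and sets C10 by a substrate-controlled alkylation. It accepts a longer redox endgame in exchange.

**Alternative 3: auxiliary-controlled intramolecular Diels–Alder.**
- Disconnection: C5–C10 and C8–C9, opening both rings to triene A7.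
- Key step: a dialkylaluminium chloride promotes the intramolecular cycloaddition, and the benzyl oxazolidinone auxiliary selects the face, giving A6.
- For: both rings and C5, C9 and C10 form in one step. C17 arrives as an ester, and the C7 silyl enol ether is a handle for placing C7=C8 through the keto ester and its enol triflate. On C17 and on alkene placement it is stronger than the chosen route.
- Against:
  - The dienophile is β,β-disubstituted, since it must create C10, which sharply lowers the reactivity of acyl oxazolidinones.
  - The electron-rich silyloxy diene may react stepwise under the Lewis acid and lose stereochemical fidelity.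
  - A7 needs a long linear synthesis with three defined alkene geometries.
  - After the cycloaddition the C12–C15 unit with C13 must still be joined to the C11 carbonyl, and C7 must be deoxygenated.
- Comparison: it needs more steps and a stoichiometric auxiliary. The chosen route buys ring B and C5 ready-made and has to close only one ring.

Key step: step 3

Assumption: bromide 4 and half-ester 8 are treated as catalogue compounds, and the C2 epimer of 7 is taken to be as usable as the one drawn, because C2 becomes a methylene group in step 10.

## Route

Step 1
Reactants: 1 (R)-carvone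
Product: 3 (5R,6S)-2,6-dimethyl-5-(prop-1-en-2-yl)cyclohex-2-en-1-one (trans-6-methylcarvone), via lithium dienolate of carvone 2 (not isolated)
Conditions: LiN(i-Pr)2, THF, −78 °C; MeI, −78 to −20 °C
Reagents that add atoms: iodomethane, CI
Why: Kinetic deprotonation at the α′-methylene (C10) gives the cross-conjugated dienolate 2, and its methylation is a standard enolate alkylation. The methyl group enters mainly trans to the isopropenyl group, with the minor epimer carried along, and this does not matter because the carbon is planarised again in step 2.

Step 2
Reactants: 3 trans-6-methylcarvone; 4 3-bromo-2-(phenylsulfonyl)prop-1-ene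
Product: 6 (5S,6S)-2,6-dimethyl-6-[2-(phenylsulfonyl)prop-2-en-1-yl]-5-(prop-1-en-2-yl)cyclohex-2-en-1-one, via lithium enolate of 6-methylcarvone 5 (not isolated)
Conditions: LiN(i-Pr)2, THF, −78 °C; then 4, −78 to 0 °C
Reagents that add atoms: none
Why: Enolate alkylation at the α′-methine builds the quaternary C10; the bromide reacts by direct or by addition–elimination (SN2′) displacement, and both paths give the same 2-sulfonylallyl group. The electrophile approaches the enolate face opposite the neighbouring isopropenyl group on C5, so C1 ends up anti to C4 and the methyl C20 syn to it, which is the relative configuration of a trans ring fusion.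

Step 3
Reactants: 6 (5S,6S)-2,6-dimethyl-6-[2-(phenylsulfonyl)prop-2-en-1-yl]-5-(prop-1-en-2-yl)cyclohex-2-en-1-one
Product: 7 (4aS,7S,8aS)-2,5,5,8a-tetramethyl-7-(phenylsulfonyl)-4a,5,6,7,8,8a-hexahydronaphthalen-1(4H)-one (trans-fused; sulfonyl group on C2 of the labdane frame, equatorial)
Conditions: Fe(acac)3 (30 mol %), PhSiH3 (2.5 equiv), EtOH/(CH2OH)2 5:1, 60 °C, 0.02 M
Reagents that add atoms: none
Why: An iron hydride formed from Fe(acac)3 and PhSiH3 transfers a hydrogen atom to the terminal carbon of the isopropenyl group in the Markovnikov sense and gives the tertiary radical at C4; this nucleophilic radical adds to the unsubstituted terminus C3 of the vinyl sulfone, and the α-sulfonyl radical so formed is reduced by divalent iron and protonated by the alcohol solvent, which returns trivalent iron to the cycle. The closest known reaction type is the Fe(acac)3/PhSiH3 reductive coupling of unactivated alkenes with electron-poor alkenes, a hydrogen-atom-transfer Giese reaction, applied here within one molecule. Ring A closes in the 6-endo-trig mode, because C3 is the far end of a 5-substituted hex-5-enyl radical, whereas 5-exo closure would need attack at the fully substituted, sulfonyl-bearing C2 and would leave an unstabilised primary radical. The only new stereocentre is C2, where the bulky sulfonyl group is expected to settle equatorial, away from the axial methyl groups on C4 and C10; either epimer serves, since C2 becomes a methylene group in step 10. C5 and C10 are not touched, so the trans fusion follows directly from the anti relationship set in step 2. The step needs hydrogen-atom transfer to the 1,1-disubstituted alkene in the presence of the enone and the vinyl sulfone, and this is secured by the preference of the metal hydride for electron-rich, lightly substituted alkenes and by the fact that the C4 radical cannot reach the enone without forming a four-membered ring. It also needs ring closure to outrun reduction of the C4 radical, which the polarity-matched acceptor held on the neighbouring ring carbon and the moderate dilution should ensure.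

Step 4
Reactants: 8 (R)-monomethyl 3-methylglutarate
Product: 9 methyl (3R)-5-hydroxy-3-methylpentanoate
Conditions: BH3·SMe2, THF, 0 °C to rt; aqueous work-up
Reagents that add atoms: none
Why: Borane reduces the free carboxylic acid through its acyloxyborane far faster than the methyl ester, so the two chain ends stay differentiated and the stereocentre is not involved. The hydroxy ester is silylated at once to forestall lactonisation.

Step 5
Reactants: 9 methyl (3R)-5-hydroxy-3-methylpentanoate
Product: 10 methyl (3R)-5-[(tert-butyldimethylsilyl)oxy]-3-methylpentanoate
Conditions: TBSCl, imidazole, DMF, 0 °C to rt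
Reagents that add atoms: tert-butyldimethylsilyl chloride, CC(C)(C)[Si](C)(C)Cl
Why: Silylation of a primary alcohol with a silyl chloride and imidazole is routine. This silyl ether is chosen because it withstands the organolithium, chromium, dissolving-metal and selenium steps that follow.

Step 6
Reactants: 10 methyl (3R)-5-[(tert-butyldimethylsilyl)oxy]-3-methylpentanoate
Product: 11 (3S)-5-[(tert-butyldimethylsilyl)oxy]-3-methylpentan-1-ol
Conditions: LiAlH4, Et2O, 0 °C
Reagents that add atoms: none
Why: Hydride reduction of the ester gives the primary alcohol whose carbon becomes C11; the silyl ether and the C13 stereocentre are inert (the descriptor changes only because the priorities change).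

Step 7
Reactants: 11 (3S)-5-[(tert-butyldimethylsilyl)oxy]-3-methylpentan-1-ol
Product: 12 tert-butyl{[(3R)-5-iodo-3-methylpentyl]oxy}dimethylsilane
Conditions: I2, PPh3, imidazole, CH2Cl2, 0 °C to rt
Reagents that add atoms: iodine, II
Why: Appel-type iodination of a primary alcohol proceeds under neutral conditions that leave the silyl ether intact; the reacting carbon is a methylene group, so no stereocentre is affected.

Step 8
Reactants: 12 tert-butyl{[(3R)-5-iodo-3-methylpentyl]oxy}dimethylsilane; 7 (4aS,7S,8aS)-2,5,5,8a-tetramethyl-7-(phenylsulfonyl)-4a,5,6,7,8,8a-hexahydronaphthalen-1(4H)-one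
Product: 15 (13S)-15-[(tert-butyldimethylsilyl)oxy]-2α-(phenylsulfonyl)labd-7-en-9-ol with the C11 chain on the α face and 9β-OH, via alkyllithium 13 (not isolated), via alkylcerium dichloride 14 (not isolated)
Conditions: 12, t-BuLi (2.0 equiv), Et2O, −78 °C; CeCl3 (anhydrous), THF, −78 °C; then 7, −78 to 0 °C
Reagents that add atoms: none
Why: Lithium–iodine exchange followed by transmetalation to cerium gives a strongly nucleophilic but weakly basic reagent that adds 1,2 to hindered enones and tolerates the α-sulfonyl C–H bond (organocerium carbonyl addition). Attack is expected on the α face, opposite the angular methyl group, but the C9 configuration is erased in step 9.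

Step 9
Reactants: 15 (13S)-15-[(tert-butyldimethylsilyl)oxy]-2α-(phenylsulfonyl)labd-7-en-9-ol
Product: 16 (13S)-15-[(tert-butyldimethylsilyl)oxy]-2α-(phenylsulfonyl)labd-8-en-7-one
Conditions: pyridinium chlorochromate, 4 Å MS, CH2Cl2, rt
Reagents that add atoms: pyridinium chlorochromate, [O-][Cr](=O)(=O)Cl.c1cc[nH+]cc1 (the C7 oxygen comes from the chromate ester; the C9 oxygen leaves with chromium)
Why: In this Babler–Dauben oxidative transposition the chromate ester of the tertiary allylic alcohol undergoes a [3,3] shift to C7 and is oxidised there, which moves the alkene to C8=C9; both C9 epimers converge. The silyl ether and the sulfone are inert to the oxidant.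

Step 10
Reactants: 16 (13S)-15-[(tert-butyldimethylsilyl)oxy]-2α-(phenylsulfonyl)labd-8-en-7-one
Product: 18 (13S)-15-[(tert-butyldimethylsilyl)oxy]labd-7-en-7-yl trifluoromethanesulfonate, via lithium C7 enolate 17 (not isolated)
Conditions: Li (4.5 equiv), t-BuOH (2.0 equiv), NH3/THF, −78 to −33 °C; evaporate NH3; PhNTf2, THF, 0 °C to rt
Reagents that add atoms: N-phenylbis(trifluoromethanesulfonimide), O=S(=O)(N(c1ccccc1)S(=O)(=O)C(F)(F)F)C(F)(F)F
Why: Dissolving-metal reduction of the enone gives the regiodefined C7 enolate; C9 is protonated axially on the α face, anti to the C10 methyl group, which sets the C9 stereocentre with the chain equatorial, and the same medium cleaves the C2–S bond (reductive desulfonylation). O-Sulfonylation of the enolate with PhNTf2 then fixes the alkene at C7=C8.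

Step 11
Reactants: 18 (13S)-15-[(tert-butyldimethylsilyl)oxy]labd-7-en-7-yl trifluoromethanesulfonate
Product: 19 (13S)-15-[(tert-butyldimethylsilyl)oxy]labd-7-ene
Conditions: Pd(OAc)2 (cat.), PPh3, Bu3N, HCO2H, DMF, 60 °C
Reagents that add atoms: none
Why: In this palladium-catalysed formate reduction of an enol triflate, zerovalent palladium inserts into the C7–O bond, formate delivers hydride with loss of CO2, and reductive elimination forms the C7–H bond without moving the alkene or touching C9.

Step 12
Reactants: 19 (13S)-15-[(tert-butyldimethylsilyl)oxy]labd-7-ene
Product: 20 (13S)-15-[(tert-butyldimethylsilyl)oxy]labd-7-en-17-ol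
Conditions: SeO2 (cat.), t-BuOOH (2 equiv), CH2Cl2, 0 °C to rt
Reagents that add atoms: selenium dioxide, O=[Se]=O (delivers the oxygen); tert-butyl hydroperoxide, CC(C)(C)OO (restores SeO2 and is the net oxygen source)
Why: Selenium dioxide allylic oxidation (ene reaction, then [2,3]-sigmatropic shift) acts at the more substituted end of a trisubstituted alkene, where the methyl group C17 is preferred over the hindered methine C9, and the two shifts return the alkene to C7=C8. The peroxide keeps selenium in its active oxide form, so little of it is needed and oxidation beyond the alcohol is limited.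

Step 13
Reactants: 20 (13S)-15-[(tert-butyldimethylsilyl)oxy]labd-7-en-17-ol
Product: 21 (13S)-labd-7-ene-15,17-diol
Conditions: TBAF, THF, 0 °C to rt
Reagents that add atoms: none
Why: Fluoride cleaves the Si–O bond of the primary silyl ether; the allylic alcohol and the alkene are unaffected.

Step 14
Reactants: 21 (13S)-labd-7-ene-15,17-diol
Product: 22 (13S)-labd-7-ene-15,17-diyl diacetate (CNP0294037.1)
Conditions: Ac2O, pyridine, DMAP (cat.), CH2Cl2, 0 °C to rt
Reagents that add atoms: acetic anhydride, CC(=O)OC(C)=O
Why: Nucleophile-catalysed acylation esterifies both primary alcohols; the mildly basic conditions neither ionise the allylic acetate nor move the alkene, and no stereocentre is involved.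

## Compound list

1 | (R)-carvone | CC1=CC[C@H](CC1=O)C(C)=C | starting material
2 | lithium cross-conjugated dienolate of (R)-carvone | CC1=CC[C@H](C=C1O[Li])C(C)=C | intermediate
3 | (5R,6S)-2,6-dimethyl-5-(prop-1-en-2-yl)cyclohex-2-en-1-one (trans-6-methylcarvone, major epimer) | CC1=CC[C@@H](C(C)=C)[C@H](C)C1=O | intermediate
4 | 3-bromo-2-(phenylsulfonyl)prop-1-ene | C=C(CBr)S(=O)(=O)c1ccccc1 | starting material
5 | lithium enolate of 6-methylcarvone | CC1=CC[C@@H](C(C)=C)C(C)=C1O[Li] | intermediate
6 | (5S,6S)-2,6-dimethyl-6-[2-(phenylsulfonyl)prop-2-en-1-yl]-5-(prop-1-en-2-yl)cyclohex-2-en-1-one | CC1=CC[C@@H](C(C)=C)[C@](C)(CC(=C)S(=O)(=O)c2ccccc2)C1=O | intermediate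
7 | (4aS,7S,8aS)-2,5,5,8a-tetramethyl-7-(phenylsulfonyl)-4a,5,6,7,8,8a-hexahydronaphthalen-1(4H)-one | CC1=CC[C@H]2C(C)(C)C[C@H](S(=O)(=O)c3ccccc3)C[C@]2(C)C1=O | intermediate
8 | (R)-monomethyl 3-methylglutarate | COC(=O)C[C@H](C)CC(=O)O | starting material
9 | methyl (3R)-5-hydroxy-3-methylpentanoate | COC(=O)C[C@H](C)CCO | intermediate
10 | methyl (3R)-5-[(tert-butyldimethylsilyl)oxy]-3-methylpentanoate | COC(=O)C[C@H](C)CCO[Si](C)(C)C(C)(C)C | intermediate
11 | (3S)-5-[(tert-butyldimethylsilyl)oxy]-3-methylpentan-1-ol | OCC[C@H](C)CCO[Si](C)(C)C(C)(C)C | intermediate
12 | tert-butyl{[(3R)-5-iodo-3-methylpentyl]oxy}dimethylsilane | ICC[C@H](C)CCO[Si](C)(C)C(C)(C)C | intermediate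
13 | {(3S)-5-[(tert-butyldimethylsilyl)oxy]-3-methylpentyl}lithium | [Li]CC[C@H](C)CCO[Si](C)(C)C(C)(C)C | intermediate
14 | {(3R)-5-[(tert-butyldimethylsilyl)oxy]-3-methylpentyl}cerium dichloride | Cl[Ce](Cl)CC[C@H](C)CCO[Si](C)(C)C(C)(C)C | intermediate
15 | (13S)-15-[(tert-butyldimethylsilyl)oxy]-2α-(phenylsulfonyl)labd-7-en-9-ol, C11 chain α, 9β-OH | CC1=CC[C@H]2C(C)(C)C[C@H](S(=O)(=O)c3ccccc3)C[C@]2(C)[C@]1(O)CC[C@H](C)CCO[Si](C)(C)C(C)(C)C | intermediate
16 | (13S)-15-[(tert-butyldimethylsilyl)oxy]-2α-(phenylsulfonyl)labd-8-en-7-one | CC1=C(CC[C@H](C)CCO[Si](C)(C)C(C)(C)C)[C@@]2(C)C[C@@H](S(=O)(=O)c3ccccc3)CC(C)(C)[C@@H]2CC1=O | intermediate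
17 | lithium (13S)-15-[(tert-butyldimethylsilyl)oxy]labd-7-en-7-olate | CC(C)(C)[Si](C)(C)OCC[C@@H](C)CC[C@H]1C(C)=C(O[Li])C[C@H]2C(C)(C)CCC[C@]12C | intermediate
18 | (13S)-15-[(tert-butyldimethylsilyl)oxy]labd-7-en-7-yl trifluoromethanesulfonate | CC(C)(C)[Si](C)(C)OCC[C@@H](C)CC[C@H]1C(C)=C(OS(=O)(=O)C(F)(F)F)C[C@H]2C(C)(C)CCC[C@]12C | intermediate
19 | (13S)-15-[(tert-butyldimethylsilyl)oxy]labd-7-ene | CC(C)(C)[Si](C)(C)OCC[C@@H](C)CC[C@H]1C(C)=CC[C@H]2C(C)(C)CCC[C@]12C | intermediate
20 | (13S)-15-[(tert-butyldimethylsilyl)oxy]labd-7-en-17-ol | CC(C)(C)[Si](C)(C)OCC[C@@H](C)CC[C@H]1C(CO)=CC[C@H]2C(C)(C)CCC[C@]12C | intermediate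
21 | (13S)-labd-7-ene-15,17-diol | OCC[C@@H](C)CC[C@H]1C(CO)=CC[C@H]2C(C)(C)CCC[C@]12C | intermediate
22 | (13S)-labd-7-ene-15,17-diyl diacetate (CNP0294037.1) | CC(=O)OCC[C@@H](C)CC[C@H]1C(COC(C)=O)=CC[C@H]2C(C)(C)CCC[C@]12C | target

## Step count and least certain steps

Total step count: 14.
Longest linear sequence: 11 steps (8 to 22 through steps 4–14). The carvone branch is 10 steps (1, 2, 3, 8–14).

**Step 3 (key step).** The most likely failure is reduction of the C4 radical before it cyclises, so that the isopropenyl group is simply hydrogenated. Hydrogen-atom transfer to the enone is a second possibility. Both arise because the iron hydride is present throughout and the closure has to form a bond to a carbon that becomes quaternary. Fallback: from 6, Markovnikov addition of HBr (HBr, AcOH, 0 °C) to the isopropenyl group gives the tertiary bromide F1. Slow addition of Bu3SnH and AIBN in refluxing benzene then generates the same C4 radical by bromine abstraction. The tin hydride concentration is kept low, so the 6-endo closure onto the vinyl sulfone precedes hydrogen transfer. The sequence returns to the route at 7.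

**Step 12.** The most likely failure is poor site selectivity of the allylic oxidation, with attack at the methine C9 or at C6, or oxidation at C17 beyond the alcohol stage. The rules for selenium dioxide favour the methyl group but do not exclude the ring positions. Fallback: from 19, epoxidation with mCPBA (NaHCO3, CH2Cl2, 0 °C) on the α face, opposite the C10 methyl group, gives the 7α,8α-epoxide F2. Diethylaluminium 2,2,6,6-tetramethylpiperidide in toluene at 0 °C removes a C17 proton and opens the epoxide to the exocyclic allylic alcohol F3. Catalytic Ph3SiOReO3 in Et2O then transposes the hydroxyl group 1,3 to the primary position, driven by the more substituted ring alkene. The sequence returns to the route at 20.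

**Step 10.** The most likely failure is loss of the enolate before or during triflation. The lithium alkoxide and sulfinate produced in the reduction can consume the triflating agent, and proton exchange can scramble the enolate or lead to over-reduction. Fallback: from 16, the same reduction is run but the enolate is trapped with Me3SiCl/Et3N, which tolerates these salts, giving the trimethylsilyl enol ether F4 after a non-aqueous work-up. MeLi in THF at 0 °C regenerates salt-free 17, which is O-sulfonylated with N-(5-chloro-2-pyridyl)bis(trifluoromethanesulfonimide). The sequence returns to the route at 18.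

**Step 9.** The most likely failure is ionisation and dehydration of the crowded tertiary allylic alcohol to dienes, in place of formation and rearrangement of the chromate ester, because C9 is flanked by the quaternary C10. Fallback: from 15, catalytic Ph3SiOReO3 in Et2O at 0 °C moves the hydroxyl group to C7 without an oxidant and gives the secondary allylic alcohol F5, favoured by the tetrasubstituted alkene. MnO2 in CH2Cl2 then oxidises F5. The sequence returns to the route at 16.

**Step 2.** The most likely failure is conjugate addition of enolate 5 to the vinyl sulfone of product already formed, or eroded facial selectivity, because 4 and its product are both Michael acceptors. Fallback: from 3, enolate 5 is alkylated with 2,3-dibromopropene, a simple allylic halide, to give the 2-bromoallyl ketone F6 with the same anti selectivity. Coupling of the vinyl bromide with PhSO2Na (CuI, sodium L-prolinate, DMSO, 90 °C) then installs the sulfonyl group. The sequence returns to the route at 6.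

## Further compounds

F1 | step 3 | (5R,6S)-5-(2-bromopropan-2-yl)-2,6-dimethyl-6-[2-(phenylsulfonyl)prop-2-en-1-yl]cyclohex-2-en-1-one | CC1=CC[C@@H](C(C)(C)Br)[C@](C)(CC(=C)S(=O)(=O)c2ccccc2)C1=O
F2 | step 12 | (13S)-15-[(tert-butyldimethylsilyl)oxy]-7α,8α-epoxylabdane | CC(C)(C)[Si](C)(C)OCC[C@@H](C)CC[C@H]1[C@]2(C)O[C@@H]2C[C@H]3C(C)(C)CCC[C@]13C
F3 | step 12 | (13S)-15-[(tert-butyldimethylsilyl)oxy]labd-8(17)-en-7α-ol | CC(C)(C)[Si](C)(C)OCC[C@@H](C)CC[C@H]1C(=C)[C@H](O)C[C@H]2C(C)(C)CCC[C@]12C
F4 | step 10 | (13S)-15-[(tert-butyldimethylsilyl)oxy]-7-[(trimethylsilyl)oxy]labd-7-ene | CC(C)(C)[Si](C)(C)OCC[C@@H](C)CC[C@H]1C(C)=C(O[Si](C)(C)C)C[C@H]2C(C)(C)CCC[C@]12C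
F5 | step 9 | (13S)-15-[(tert-butyldimethylsilyl)oxy]-2α-(phenylsulfonyl)labd-8-en-7β-ol | CC1=C(CC[C@H](C)CCO[Si](C)(C)C(C)(C)C)[C@@]2(C)C[C@@H](S(=O)(=O)c3ccccc3)CC(C)(C)[C@@H]2C[C@@H]1O
F6 | step 2 | (5S,6S)-6-(2-bromoprop-2-en-1-yl)-2,6-dimethyl-5-(prop-1-en-2-yl)cyclohex-2-en-1-one | CC1=CC[C@@H](C(C)=C)[C@](C)(CC(Br)=C)C1=O
A1 | alternative 1 | (E,E,E)-geranylgeranyl diphosphate | CC(C)=CCC/C(C)=C/CC/C(C)=C/CC/C(C)=C/COP(=O)(O)OP(=O)(O)O
A2 | alternative 1 | labda-7,13E-dien-15-yl diphosphate | C/C(=C\COP(=O)(O)OP(=O)(O)O)CC[C@H]1C(C)=CC[C@H]2C(C)(C)CCC[C@]12C
A3 | alternative 2 | (E)-2,4,4-trimethylhepta-2,6-dienal | O=C/C(C)=C/C(C)(C)CC=C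
A4 | alternative 2 | (3S)-7-(acetoxymethyl)-3-methylnona-6,8-dien-1-yl acetate, chain trans to the vinyl group | C=C/C(COC(C)=O)=C/CC[C@H](C)CCOC(C)=O
A5 | alternative 2 | ring B cycloadduct aldehyde with C5, C9 and C10 set, carrying the formyl carbon C1 and the 2-methylpent-4-en-2-yl arm | CC(=O)OCC[C@@H](C)CC[C@H]1C(COC(C)=O)=CC[C@@H](C(C)(C)CC=C)[C@]1(C)C=O
A6 | alternative 3 | trans-fused cycloadduct: acyl (S)-4-benzyloxazolidinone on C9, methyl ester on C8, silyl enol ether at C6=C7 | O=C(N3[C@@H](Cc4ccccc4)COC3=O)[C@H]1[C@@H](C(=O)OC)C(O[Si](C)(C)C(C)(C)C)=C[C@H]2C(C)(C)CCC[C@]12C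
A7 | alternative 3 | triene: methyl (2Z,4E)-3-silyloxydienoate tethered to an (E)-3-methylenoyl (S)-4-benzyloxazolidinone | COC(=O)/C=C(O[Si](C)(C)C(C)(C)C)/C=C/C(C)(C)CCC/C(C)=C/C(=O)N1[C@@H](Cc2ccccc2)COC1=O
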